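**Plan**

- Retrosynthesis: the lactone C1–O bond and the C3–H bond (from a C3 peroxy hemiketal) are cut first. The O–O bridge between C3 and C6 is then taken out as O2, which leaves a C3–C6 bond, so the 1,2-dioxane (O, O, C3, C4, C5, C6) is traced to a cyclobutanol (C3, C4, C5, C6; OH on C3). That ring is cut at C3–C6 to a γ-C–H of a β-keto ester, and the chain at C2–C3 (Claisen), C5–C6 (epoxide opening) and C11=C12 (Julia–Kocienski).
- Enabling feature: the peroxide spans C3 and C6; C6 is fully alkylated (tertiary radical on ring opening) and C3 can stand at the ketone level, so the strained C3–C6 bond breaks by alkoxy-radical β-scission and O2 is inserted. The chloroacetate on the C4 oxygen is the helper (steers the scission, later shields one face of C3) and is removed at the end.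
- Forward order: side chain from (R)-citronellal and a styryl sulfone; C3–C5 from a methylglycidate; β-keto ester; cyclobutane ring by Norrish–Yang photocyclisation; 1,2-dioxane ring by O2 insertion; C3 reduction; γ-lactone ring last.
- Stereochemistry: C8 from (R)-citronellal; C4 from methyl (S)-2-methylglycidate; C3 by anti hydride delivery to the acyloxy-bridged peroxycarbenium ion (only the cis isomer can lactonise); both E alkenes from the styryl alcohol and the Julia–Kocienski step.
- C6 is formed when O2 meets a planar radical and has no strong control element; both epimers are expected and are separated after step 12.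

Key step: step 11

Remark: atoms are numbered C1 (lactone carbonyl) to C16 (benzylic alkene carbon); the carbon that becomes C6 is carried as an epimer mixture until it turns into a radical in step 11; the styryl alcohol and the glycidate are taken as purchasable.

**Route**

Step 1
Reactants: 1 (R)-citronellal
Product: 2 (4R)-4,8-dimethylnon-7-en-2-ol (C2 epimer mixture)
Conditions: MeMgBr, Et2O, 0 °C
Reagents that add atoms: MeMgBr (methylmagnesium bromide), C[Mg]Br
Why: Grignard addition to the aldehyde; the new carbinol carbon (later C6) needs no control because it becomes a planar radical in step 11.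

Step 2
Reactants: 2 (4R)-4,8-dimethylnon-7-en-2-ol
Product: 3 (6R)-8-bromo-2,6-dimethylnon-2-ene (C8 epimer mixture)
Conditions: CBr4, PPh3, CH2Cl2, 0 °C
Reagents that add atoms: carbon tetrabromide, BrC(Br)(Br)Br
Why: Appel reaction (SN2 displacement of the oxyphosphonium group by bromide) gives the secondary bromide needed for the later Grignard reagent; its configuration is again irrelevant.

Step 3
Reactants: 3 (6R)-8-bromo-2,6-dimethylnon-2-ene
Product: 5 (4R)-6-bromo-4-methylheptanal, via ozonide 4 (not isolated)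
Conditions: O3, CH2Cl2, −78 °C; then Me2S, −78 °C to rt
Reagents that add atoms: ozone, [O-][O+]=O
Why: Ozonolysis with reductive work-up cuts the trisubstituted alkene to the C11 aldehyde; the alkyl bromide and the C8 centre are inert to ozone.

Step 4
Reactants: 6 (4E)-5-phenylpent-4-en-1-ol; 7 1-phenyl-1H-tetrazole-5-thiol
Product: 8 1-phenyl-5-{[(4E)-5-phenylpent-4-en-1-yl]sulfanyl}-1H-tetrazole
Conditions: PPh3, DIAD, THF, 0 °C to rt
Reagents that add atoms: none
Why: Mitsunobu reaction of the primary alcohol with the acidic tetrazole thiol gives the thioether without touching the E styrene.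

Step 5
Reactants: 8 1-phenyl-5-{[(4E)-5-phenylpent-4-en-1-yl]sulfanyl}-1H-tetrazole
Product: 9 1-phenyl-5-{[(4E)-5-phenylpent-4-en-1-yl]sulfonyl}-1H-tetrazole
Conditions: H2O2 (30% aq), (NH4)6Mo7O24·4H2O (cat.), EtOH, 0 °C to rt
Reagents that add atoms: hydrogen peroxide, OO
Why: Molybdate-catalysed oxidation of the sulfide to the sulfone, which should be selective for sulfur over the styrene under these conditions.

Step 6
Reactants: 9 1-phenyl-5-{[(4E)-5-phenylpent-4-en-1-yl]sulfonyl}-1H-tetrazole; 5 (4R)-6-bromo-4-methylheptanal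
Product: 10 [(1E,5E,9R)-11-bromo-9-methyldodeca-1,5-dien-1-yl]benzene (C11 epimer mixture)
Conditions: KN(SiMe3)2, DME, −60 °C; then 5, −60 °C to rt
Reagents that add atoms: none
Why: Julia–Kocienski olefination: addition of the metalated sulfone to the aldehyde, Smiles rearrangement and anti elimination of SO2 and tetrazolate should give the E C11=C12 alkene, favoured by the potassium counter-ion in DME.

Step 7
Reactants: 10 [(1E,5E,9R)-11-bromo-9-methyldodeca-1,5-dien-1-yl]benzene; 11 methyl (2S)-2-methyloxirane-2-carboxylate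
Product: 13 methyl (2S,6R,9E,13E)-2-hydroxy-2,4,6-trimethyl-14-phenyltetradeca-9,13-dienoate (C4 epimer mixture), via Grignard reagent 12 (not isolated)
Conditions: Mg, THF, 40 °C; then CuBr·SMe2 (10 mol %), 11, THF, −40 °C
Reagents that add atoms: none
Why: Copper-catalysed SN2 opening of the 2,2-disubstituted epoxide at its CH2 terminus (C5) by the secondary alkyl Grignard reagent, faster than ester addition at low temperature; the C4 centre is not touched, so its (S) configuration is that of the glycidate.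

Step 8
Reactants: 13 methyl (2S,6R,9E,13E)-2-hydroxy-2,4,6-trimethyl-14-phenyltetradeca-9,13-dienoate
Product: 14 tert-butyl (4S,8R,11E,15E)-4-hydroxy-4,6,8-trimethyl-3-oxo-16-phenylhexadeca-11,15-dienoate (C6 epimer mixture)
Conditions: tert-butyl acetate, LiN(iPr)2 (3.5 equiv each), THF, −78 °C; then 13, −78 to −20 °C
Reagents that add atoms: tert-butyl acetate, CC(=O)OC(C)(C)C
Why: Crossed Claisen condensation: the lithium enolate of tert-butyl acetate acylates at the methyl ester, the excess enolate covering the tertiary OH and the acidic product.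

Step 9
Reactants: 14 tert-butyl (4S,8R,11E,15E)-4-hydroxy-4,6,8-trimethyl-3-oxo-16-phenylhexadeca-11,15-dienoate
Product: 15 tert-butyl (4S,8R,11E,15E)-4-[(chloroacetyl)oxy]-4,6,8-trimethyl-3-oxo-16-phenylhexadeca-11,15-dienoate (C6 epimer mixture)
Conditions: (ClCH2CO)2O, DMAP, pyridine, CH2Cl2, 0 °C to rt
Reagents that add atoms: chloroacetic anhydride, O=C(CCl)OC(=O)CCl
Why: DMAP-catalysed acylation of the tertiary alcohol installs the electron-poor, participating and mildly removable chloroacetate on the C4 oxygen.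

Step 10
Reactants: 15 tert-butyl (4S,8R,11E,15E)-4-[(chloroacetyl)oxy]-4,6,8-trimethyl-3-oxo-16-phenylhexadeca-11,15-dienoate
Product: 16 tert-butyl 2-{(2S)-2-[(chloroacetyl)oxy]-1-hydroxy-2,4-dimethyl-4-[(2R,5E,9E)-2-methyl-10-phenyldeca-5,9-dien-1-yl]cyclobutyl}acetate (C1/C4 epimer mixture of the ring)
Conditions: hν (313 nm, Pyrex), degassed benzene (0.005 M), 15 °C
Reagents that add atoms: none
Why: Norrish–Yang photocyclisation: the n,π* excited C3 ketone abstracts the tertiary γ-hydrogen at C6 through a six-membered transition state and the 1,4-biradical closes the C3–C6 bond, the quaternary C4 disfavouring fragmentation; the new centres C3 and C6 need no control because both are erased in step 11.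

Step 11
Reactants: 16 tert-butyl 2-{(2S)-2-[(chloroacetyl)oxy]-1-hydroxy-2,4-dimethyl-4-[(2R,5E,9E)-2-methyl-10-phenyldeca-5,9-dien-1-yl]cyclobutyl}acetate
Product: 18 tert-butyl 2-{(4S)-4-[(chloroacetyl)oxy]-3-hydroxy-4,6-dimethyl-6-[(2R,5E,9E)-2-methyl-10-phenyldeca-5,9-dien-1-yl]-1,2-dioxan-3-yl}acetate (C3/C6 epimer mixture), via hydroperoxy ketone 17 (not isolated)
Conditions: Co(acac)2 (20 mol %), O2 (1 atm), ClCH2CH2Cl, 40 °C
Reagents that add atoms: dioxygen, O=O
Why: Co(acac)2 and O2 turn the tertiary cyclobutanol into a trivalent-cobalt alkoxide that releases the C3 alkoxy radical; strain-driven β-scission of the C3–C6 bond re-forms the C3 ketone and a tertiary C6 radical, O2 adds to it, and divalent cobalt reduces the peroxyl radical to hydroperoxide 17, whose OOH adds to the C3 ketone, so the four-membered carbocycle grows by two oxygen atoms into the 1,2-dioxane. The closest known reaction type is the Co(acac)2-catalysed aerobic oxidative ring expansion of cyclobutanols to 1,2-dioxan-3-ols. The ring closes by 6-exo-trig attack of the hydroperoxide oxygen on the carbonyl (reversible hemiketalisation). C6 is created when O2 meets a planar open-chain radical, with only the 1,3-related C4 centre as a weak bias, so both C6 epimers are expected and are separated after step 12; C3 is an equilibrating hemiketal centre that is reset in step 12, and C4 and C8 are not touched. The step needs β-scission of C3–C6 and not of C3–C4 or C3–C2: C6 is fully alkylated and gives an electron-rich tertiary radical, whereas the chloroacetoxy group makes the C4 radical electron-poor in the polar transition state and loss of C2 brings no strain relief. No hydride donor is present, so the styrene and the 1,2-disubstituted alkene, which hydrogen-atom-transfer hydroperoxidation would attack, stay intact, and O2 capture should outrun 6-exo cyclisation of the C6 radical onto C11=C12.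

Step 12
Reactants: 18 tert-butyl 2-{(4S)-4-[(chloroacetyl)oxy]-3-hydroxy-4,6-dimethyl-6-[(2R,5E,9E)-2-methyl-10-phenyldeca-5,9-dien-1-yl]-1,2-dioxan-3-yl}acetate
Product: 19 tert-butyl 2-{(3S,4S,6R)-4-[(chloroacetyl)oxy]-4,6-dimethyl-6-[(2R,5E,9E)-2-methyl-10-phenyldeca-5,9-dien-1-yl]-1,2-dioxan-3-yl}acetate
Conditions: Et3SiH (5 equiv), Me3SiOTf (0.5 equiv), CH2Cl2, −78 °C; then chromatography to remove the (6S) epimer
Reagents that add atoms: none
Why: Ionic hydrogenation of the peroxy hemiketal: Me3SiOTf ionises C3–OH to a peroxycarbenium ion that the chloroacetoxy carbonyl on C4 bridges as an acyloxonium ion, so hydride from Et3SiH enters anti to the C4 oxygen and sets C3 as (S) with the acetate arm cis to that oxygen.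

Step 13
Reactants: 19 tert-butyl 2-{(3S,4S,6R)-4-[(chloroacetyl)oxy]-4,6-dimethyl-6-[(2R,5E,9E)-2-methyl-10-phenyldeca-5,9-dien-1-yl]-1,2-dioxan-3-yl}acetate
Product: 21 γ-lactone (C1 carboxyl to the C4 oxygen) of 2-{(3S,4S,6R)-4-hydroxy-4,6-dimethyl-6-[(2R,5E,9E)-2-methyl-10-phenyldeca-5,9-dien-1-yl]-1,2-dioxan-3-yl}acetic acid (the target), via hydroxy ester 20 (not isolated)
Conditions: K2CO3 (0.2 equiv), MeOH, 0 °C; then CF3CO2H, CH2Cl2, 0 °C to rt
Reagents that add atoms: none
Why: Base-catalysed methanolysis removes the chloroacetate and acid then cleaves the tert-butyl ester, the 4-hydroxy acid closing to the γ-lactone (5-exo-trig acyl substitution), which only the cis C3/C4 arrangement allows.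

**Compound list**

1 | (R)-citronellal | C[C@H](CCC=C(C)C)CC=O | starting material
2 | (4R)-4,8-dimethylnon-7-en-2-ol (C2 epimer mixture) | C[C@H](CCC=C(C)C)CC(C)O | intermediate
3 | (6R)-8-bromo-2,6-dimethylnon-2-ene (C8 epimer mixture) | C[C@H](CCC=C(C)C)CC(C)Br | intermediate
4 | 3-[(3R)-5-bromo-3-methylhexyl]-5,5-dimethyl-1,2,4-trioxolane (ozonide) | C[C@H](CCC1OOC(C)(C)O1)CC(C)Br | intermediate
5 | (4R)-6-bromo-4-methylheptanal | C[C@H](CCC=O)CC(C)Br | intermediate
6 | (4E)-5-phenylpent-4-en-1-ol | OCCC/C=C/c1ccccc1 | starting material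
7 | 1-phenyl-1H-tetrazole-5-thiol | Sc1nnnn1-c1ccccc1 | starting material
8 | 1-phenyl-5-{[(4E)-5-phenylpent-4-en-1-yl]sulfanyl}-1H-tetrazole | S(CCC/C=C/c1ccccc1)c1nnnn1-c1ccccc1 | intermediate
9 | 1-phenyl-5-{[(4E)-5-phenylpent-4-en-1-yl]sulfonyl}-1H-tetrazole | O=S(=O)(CCC/C=C/c1ccccc1)c1nnnn1-c1ccccc1 | intermediate
10 | [(1E,5E,9R)-11-bromo-9-methyldodeca-1,5-dien-1-yl]benzene | C[C@H](CC/C=C/CC/C=C/c1ccccc1)CC(C)Br | intermediate
11 | methyl (2S)-2-methyloxirane-2-carboxylate | C[C@]1(CO1)C(=O)OC | starting material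
12 | [(4R,7E,11E)-4-methyl-12-phenyldodeca-7,11-dien-2-yl]magnesium bromide | C[C@H](CC/C=C/CC/C=C/c1ccccc1)CC(C)[Mg]Br | intermediate
13 | methyl (2S,6R,9E,13E)-2-hydroxy-2,4,6-trimethyl-14-phenyltetradeca-9,13-dienoate | C[C@H](CC/C=C/CC/C=C/c1ccccc1)CC(C)C[C@](C)(O)C(=O)OC | intermediate
14 | tert-butyl (4S,8R,11E,15E)-4-hydroxy-4,6,8-trimethyl-3-oxo-16-phenylhexadeca-11,15-dienoate | C[C@H](CC/C=C/CC/C=C/c1ccccc1)CC(C)C[C@](C)(O)C(=O)CC(=O)OC(C)(C)C | intermediate
15 | tert-butyl (4S,8R,11E,15E)-4-[(chloroacetyl)oxy]-4,6,8-trimethyl-3-oxo-16-phenylhexadeca-11,15-dienoate | C[C@H](CC/C=C/CC/C=C/c1ccccc1)CC(C)C[C@](C)(OC(=O)CCl)C(=O)CC(=O)OC(C)(C)C | intermediate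
16 | tert-butyl 2-{(2S)-2-[(chloroacetyl)oxy]-1-hydroxy-2,4-dimethyl-4-[(2R,5E,9E)-2-methyl-10-phenyldeca-5,9-dien-1-yl]cyclobutyl}acetate | C[C@H](CC/C=C/CC/C=C/c1ccccc1)CC1(C)C[C@](C)(OC(=O)CCl)C1(O)CC(=O)OC(C)(C)C | intermediate
17 | tert-butyl (4S,8R,11E,15E)-4-[(chloroacetyl)oxy]-6-hydroperoxy-4,6,8-trimethyl-3-oxo-16-phenylhexadeca-11,15-dienoate (C6 epimer mixture) | C[C@H](CC/C=C/CC/C=C/c1ccccc1)CC(C)(OO)C[C@](C)(OC(=O)CCl)C(=O)CC(=O)OC(C)(C)C | intermediate
18 | tert-butyl 2-{(4S)-4-[(chloroacetyl)oxy]-3-hydroxy-4,6-dimethyl-6-[(2R,5E,9E)-2-methyl-10-phenyldeca-5,9-dien-1-yl]-1,2-dioxan-3-yl}acetate (C3/C6 epimer mixture) | C[C@H](CC/C=C/CC/C=C/c1ccccc1)CC1(C)C[C@](C)(OC(=O)CCl)C(O)(CC(=O)OC(C)(C)C)OO1 | intermediate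
19 | tert-butyl 2-{(3S,4S,6R)-4-[(chloroacetyl)oxy]-4,6-dimethyl-6-[(2R,5E,9E)-2-methyl-10-phenyldeca-5,9-dien-1-yl]-1,2-dioxan-3-yl}acetate | C[C@H](CC/C=C/CC/C=C/c1ccccc1)C[C@]1(C)C[C@](C)(OC(=O)CCl)[C@H](CC(=O)OC(C)(C)C)OO1 | intermediate
20 | tert-butyl 2-{(3S,4S,6R)-4-hydroxy-4,6-dimethyl-6-[(2R,5E,9E)-2-methyl-10-phenyldeca-5,9-dien-1-yl]-1,2-dioxan-3-yl}acetate | C[C@H](CC/C=C/CC/C=C/c1ccccc1)C[C@]1(C)C[C@](C)(O)[C@H](CC(=O)OC(C)(C)C)OO1 | intermediate
21 | γ-lactone of 2-{(3S,4S,6R)-4-hydroxy-4,6-dimethyl-6-[(2R,5E,9E)-2-methyl-10-phenyldeca-5,9-dien-1-yl]-1,2-dioxan-3-yl}acetic acid (CNP0365311.2) | C[C@H](CC/C=C/CC/C=C/c1ccccc1)C[C@]1(C)C[C@]2(C)OC(=O)C[C@@H]2OO1 | target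

**Totals and risks**

Total step count: 13. Longest linear sequence: 11 steps (steps 1–3 and 6–13).

Steps most likely to fail:

1. Step 11. The alkoxy radical may fragment toward C4 (cleavage of C3–C4) in place of C3–C6, or the tertiary β-hydroxy ester may be lost by retro-aldol cleavage on cobalt. The fallback sets out from 15 and comes back at 18. Compound 15 is irradiated (313 nm) in O2-saturated benzene, so that the triplet C3/C6 1,4-biradical of the Norrish–Yang pathway is intercepted by O2 before it closes; this oxygen trapping of such biradicals to 3-hydroxy-1,2-dioxanes is recalled as known chemistry and should be confirmed before it is relied on. No alkoxy radical is formed, so the C3–C4 bond is never at risk, and no new compound is made.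

2. Step 10. Triplet energy transfer from the excited ketone to the styrene may quench the hydrogen abstraction and scramble the E geometry. The fallback sets out from 5 and comes back at 16, with the styrene added only after the photochemical step. Pent-4-en-1-ol and 7 give 5-(pent-4-en-1-ylsulfanyl)-1-phenyl-1H-tetrazole F1 (Mitsunobu), which is oxidised to 5-(pent-4-en-1-ylsulfonyl)-1-phenyl-1H-tetrazole F2. Julia–Kocienski olefination of 5 with F2 gives (5E,9R)-11-bromo-9-methyldodeca-1,5-diene F3. Its Grignard reagent [(4R,7E)-4-methyldodeca-7,11-dien-2-yl]magnesium bromide F4 opens 11 under CuBr·SMe2 catalysis to methyl (2S,6R,9E)-2-hydroxy-2,4,6-trimethyltetradeca-9,13-dienoate F5. Claisen condensation as in step 8 gives tert-butyl (4S,8R,11E)-4-hydroxy-4,6,8-trimethyl-3-oxohexadeca-11,15-dienoate F6, and acylation as in step 9 gives tert-butyl (4S,8R,11E)-4-[(chloroacetyl)oxy]-4,6,8-trimethyl-3-oxohexadeca-11,15-dienoate F7. Irradiation as in step 10, now without a low-energy triplet acceptor, gives tert-butyl 2-{(2S)-2-[(chloroacetyl)oxy]-1-hydroxy-2,4-dimethyl-4-[(2R,5E)-2-methyldeca-5,9-dien-1-yl]cyclobutyl}acetate F8. Cross-metathesis of the terminal alkene of F8 with styrene (second-generation Grubbs catalyst, CH2Cl2, 40 °C) should then give the E styrene 16.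

3. Step 12. Hydride may be delivered to the wrong face of the peroxycarbenium ion if acyloxonium bridging is incomplete. The fallback sets out from 18 and comes back at 21, replacing kinetic face control by a thermodynamic funnel. The reduction is run as before and the C3 epimers are not separated, so 19 is carried on together with tert-butyl 2-{(3R,4S,6R)-4-[(chloroacetyl)oxy]-4,6-dimethyl-6-[(2R,5E,9E)-2-methyl-10-phenyldeca-5,9-dien-1-yl]-1,2-dioxan-3-yl}acetate F9. K2CO3 in MeOH gives 20 and tert-butyl 2-{(3R,4S,6R)-4-hydroxy-4,6-dimethyl-6-[(2R,5E,9E)-2-methyl-10-phenyldeca-5,9-dien-1-yl]-1,2-dioxan-3-yl}acetate F10. Et2NH in CF3CH2OH then opens F10 by retro-oxa-Michael elimination to tert-butyl (2E,4S,6R,8R,11E,15E)-6-hydroperoxy-4-hydroxy-4,6,8-trimethyl-16-phenylhexadeca-2,11,15-trienoate F11, whose hydroperoxide adds back to the enoate reversibly (the known base-mediated intramolecular hydroperoxide Michael addition). Only 20 is drained from the equilibrium by lactonisation (CF3CO2H) to 21.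

Further compounds
F0 | step 11 | none | none
F1 | step 10 | 5-(pent-4-en-1-ylsulfanyl)-1-phenyl-1H-tetrazole | C=CCCCSc1nnnn1-c1ccccc1
F2 | step 10 | 5-(pent-4-en-1-ylsulfonyl)-1-phenyl-1H-tetrazole | C=CCCCS(=O)(=O)c1nnnn1-c1ccccc1
F3 | step 10 | (5E,9R)-11-bromo-9-methyldodeca-1,5-diene | C[C@H](CC/C=C/CCC=C)CC(C)Br
F4 | step 10 | [(4R,7E)-4-methyldodeca-7,11-dien-2-yl]magnesium bromide | C[C@H](CC/C=C/CCC=C)CC(C)[Mg]Br
F5 | step 10 | methyl (2S,6R,9E)-2-hydroxy-2,4,6-trimethyltetradeca-9,13-dienoate | C[C@H](CC/C=C/CCC=C)CC(C)C[C@](C)(O)C(=O)OC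
F6 | step 10 | tert-butyl (4S,8R,11E)-4-hydroxy-4,6,8-trimethyl-3-oxohexadeca-11,15-dienoate | C[C@H](CC/C=C/CCC=C)CC(C)C[C@](C)(O)C(=O)CC(=O)OC(C)(C)C
F7 | step 10 | tert-butyl (4S,8R,11E)-4-[(chloroacetyl)oxy]-4,6,8-trimethyl-3-oxohexadeca-11,15-dienoate | C[C@H](CC/C=C/CCC=C)CC(C)C[C@](C)(OC(=O)CCl)C(=O)CC(=O)OC(C)(C)C
F8 | step 10 | tert-butyl 2-{(2S)-2-[(chloroacetyl)oxy]-1-hydroxy-2,4-dimethyl-4-[(2R,5E)-2-methyldeca-5,9-dien-1-yl]cyclobutyl}acetate | C[C@H](CC/C=C/CCC=C)CC1(C)C[C@](C)(OC(=O)CCl)C1(O)CC(=O)OC(C)(C)C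
F9 | step 12 | tert-butyl 2-{(3R,4S,6R)-4-[(chloroacetyl)oxy]-4,6-dimethyl-6-[(2R,5E,9E)-2-methyl-10-phenyldeca-5,9-dien-1-yl]-1,2-dioxan-3-yl}acetate | C[C@H](CC/C=C/CC/C=C/c1ccccc1)C[C@]1(C)C[C@](C)(OC(=O)CCl)[C@@H](CC(=O)OC(C)(C)C)OO1
F10 | step 12 | tert-butyl 2-{(3R,4S,6R)-4-hydroxy-4,6-dimethyl-6-[(2R,5E,9E)-2-methyl-10-phenyldeca-5,9-dien-1-yl]-1,2-dioxan-3-yl}acetate | C[C@H](CC/C=C/CC/C=C/c1ccccc1)C[C@]1(C)C[C@](C)(O)[C@@H](CC(=O)OC(C)(C)C)OO1
F11 | step 12 | tert-butyl (2E,4S,6R,8R,11E,15E)-6-hydroperoxy-4-hydroxy-4,6,8-trimethyl-16-phenylhexadeca-2,11,15-trienoate | C[C@H](CC/C=C/CC/C=C/c1ccccc1)C[C@@](C)(OO)C[C@](C)(O)/C=C/C(=O)OC(C)(C)C
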